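**Plan**

- The target is an achiral 1H-pyrrole: C2 carries CO2H, C3 and C4 each carry an indol-3-yl group, and C5 carries acetyl. Read as two pieces, N1–C2 with its carboxyl group is a glycine unit, and C3–C4–C5 is a three-carbon enone unit holding both indoles, so ring closure of a glycine imine of a 1,2-di(indolyl) enone makes the C2–C3 bond.
- Retrosynthesis: adjust functional groups first (CO2H from CO2Me, indole N–H from N–Ts, C5 acetyl from C5 ethyl), then cut the pyrrole C2–C3 bond and the N1–C5 bond. This leads to glycine methyl ester and a bis(N-tosylindolyl) ethyl enone.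
- The enone is cut at its C=C bond into a 1-(indol-3-yl)butan-2-one and 1-tosylindole-3-carboxaldehyde; the ketone is cut at its CO–ethyl bond back to indole-3-acetic acid.
- Forward: chain first, ring last. Both indoles are bought as rings; ketone and aldehyde are condensed, nitrogen enters as the ketimine, and the pyrrole (the only ring made) is closed and aromatized in step 7. Oxidation of the ethyl group and one global deprotection finish the route.
- Stereochemistry: the target has no stereocentre; the alkene geometry and the sp3 centres of the dihydropyrrole are erased on aromatization.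

Key step: step 7

Remark: tosyl (Ts) = 4-methylphenylsulfonyl throughout; intermediates with sp3 stereocentres are racemic, and the C=N geometry of the ketimine is left open because it equilibrates under the conditions of its use.

**Step 1**
Reactants: 1 indole-3-acetic acid
Product: 2 2-(1H-indol-3-yl)-N-methoxy-N-methylacetamide
Conditions: MeNHOMe·HCl, EDC·HCl, HOBt (cat.), Et3N, CH2Cl2, 0 °C → rt
Reagents that add atoms: N,O-dimethylhydroxylamine hydrochloride, CNOC.Cl
Why: Carbodiimide-mediated amide coupling of an arylacetic acid with N,O-dimethylhydroxylamine (Weinreb amide formation) is routine and needs no protection of the indole N–H.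

**Step 2**
Reactants: 2 2-(1H-indol-3-yl)-N-methoxy-N-methylacetamide
Product: 3 N-methoxy-N-methyl-2-(1-tosylindol-3-yl)acetamide
Conditions: NaH, DMF, 0 °C; then TsCl, 0 °C → rt
Reagents that add atoms: p-toluenesulfonyl chloride, Cc1ccc(S(=O)(=O)Cl)cc1
Why: The indole N–H is the most acidic site of 2, so one equivalent of NaH gives the indolide, which is sulfonylated on nitrogen (N-tosylation); the sulfonyl group later shields the indole from DDQ and from the cerium oxidant.

**Step 3**
Reactants: 3 N-methoxy-N-methyl-2-(1-tosylindol-3-yl)acetamide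
Product: 4 1-(1-tosylindol-3-yl)butan-2-one
Conditions: EtMgBr, THF, −10 → 0 °C; then 1 M HCl
Reagents that add atoms: ethylmagnesium bromide, CC[Mg]Br
Why: Weinreb ketone synthesis: the magnesium chelate of the tetrahedral adduct survives until the acidic quench, so exactly one ethyl group is delivered, and the N-sulfonyl group is inert to the Grignard reagent at this temperature.

**Step 4**
Reactants: 5 indole-3-carboxaldehyde
Product: 6 1-tosylindole-3-carboxaldehyde
Conditions: TsCl, Et3N, DMAP (cat.), CH2Cl2, 0 °C → rt
Reagents that add atoms: p-toluenesulfonyl chloride, Cc1ccc(S(=O)(=O)Cl)cc1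
Why: The formyl group acidifies the indole N–H enough for amine/DMAP-mediated N-sulfonylation, and removing the nitrogen lone pair from conjugation turns the vinylogous formamide into a competent aldehyde electrophile.

**Step 5**
Reactants: 4 1-(1-tosylindol-3-yl)butan-2-one; 6 1-tosylindole-3-carboxaldehyde
Product: 7 (E)-1,2-bis(1-tosylindol-3-yl)pent-1-en-3-one
Conditions: piperidine (cat.), AcOH (cat.), toluene, reflux, azeotropic removal of water
Reagents that add atoms: none
Why: Knoevenagel-type condensation at the methylene flanked by the carbonyl and the indolyl ring, which is far more acidic than the ethyl CH2, should give mainly the E enone (acyl group trans to the β-indolyl); the geometry is erased in step 7.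

**Step 6**
Reactants: 7 (E)-1,2-bis(1-tosylindol-3-yl)pent-1-en-3-one; 8 glycine methyl ester hydrochloride
Product: 9 methyl N-[(1E)-1,2-bis(1-tosylindol-3-yl)pent-1-en-3-ylidene]glycinate
Conditions: TiCl4 (0.6 equiv), Et3N, CH2Cl2, 0 °C → rt; filtered through Celite, used crude
Reagents that add atoms: none
Why: TiCl4 serves as Lewis acid and irreversible water scavenger, which drives condensation of a primary amine with a hindered α-aryl enone carbonyl (TiCl4-mediated ketimine formation), while the encumbered β-carbon disfavours conjugate addition of the amine.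

**Step 7**
Reactants: 9 methyl N-[(1E)-1,2-bis(1-tosylindol-3-yl)pent-1-en-3-ylidene]glycinate
Product: 11 methyl 5-ethyl-3,4-bis(1-tosylindol-3-yl)-1H-pyrrole-2-carboxylate, via dihydropyrrole ester 10 (not isolated)
Conditions: DBU (0.3 equiv), THF, 60 °C; then AcOH (0.3 equiv), DDQ (1.1 equiv), 0 °C → rt
Reagents that add atoms: none
Why: DBU reversibly removes a proton from the glycinate CH2, which is activated by both the ester and the imine nitrogen, giving a six-electron 2-azapentadienyl anion spread over C2, N1, C5, C4 and C3 (pyrrole numbering). This anion should undergo a thermally allowed disrotatory 1,5-electrocyclization (formally a 5-endo-trig closure) that forms the C2–C3 bond and the five-membered ring, and reprotonation by protonated DBU releases pyrroline 10 and returns the base. The closest known reaction type is the electrocyclization/oxidation sequence of glycine ester imines of chalcone-type enones to pyrrole-2-carboxylates. The sp3 centres at C2, C3 and C4 of 10 are transient and vanish when DDQ abstracts hydride and the ring aromatizes, so no stereocontrol is required. The step needs site-selective deprotonation, secured by the much higher acidity of the glycinate CH2 over the ethyl CH2, and ring closure in preference to intermolecular Michael addition, secured by the conjugated chain that holds both termini together and by the hindered trisubstituted β-carbon. A slight excess of DDQ at 0 °C to room temperature should spare the 5-ethyl group and the N-tosylindoles, because the ester lowers the electron density of the new pyrrole.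

**Step 8**
Reactants: 11 methyl 5-ethyl-3,4-bis(1-tosylindol-3-yl)-1H-pyrrole-2-carboxylate
Product: 12 methyl 5-acetyl-3,4-bis(1-tosylindol-3-yl)-1H-pyrrole-2-carboxylate
Conditions: (NH4)2Ce(NO3)6 (4.5 equiv), THF/AcOH/H2O, 0 °C → rt
Reagents that add atoms: water, O
Why: Single-electron oxidation of the pyrrole by tetravalent cerium and loss of an α-proton from the ethyl group give an azafulvenium ion that water traps, and a second such cycle takes the carbinol to the ketone (cerium-mediated oxidation of an α-alkyl group of a pyrrole-2-carboxylate to acyl); the N-tosylindoles are electron-poor and the pyrrole ring is fully substituted, so no competing site is expected.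

**Step 9**
Reactants: 12 methyl 5-acetyl-3,4-bis(1-tosylindol-3-yl)-1H-pyrrole-2-carboxylate
Product: 13 5-acetyl-3,4-di(1H-indol-3-yl)-1H-pyrrole-2-carboxylic acid (target)
Conditions: KOH (excess), 1,4-dioxane/H2O, 80 °C; then 1 M HCl to pH 3, 0 °C
Reagents that add atoms: potassium hydroxide, [K+].[OH-]
Why: Hydroxide attacks the sulfonyl sulfur of both N-tosylindoles, which expel the stabilized indolide, and saponifies the methyl ester (base-mediated N-desulfonylation and ester hydrolysis); the 5-acetyl group stabilizes the pyrrole-2-carboxylic acid against decarboxylation during the cold, mild acidification.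

**Compound list**

1 | indole-3-acetic acid | OC(=O)Cc1c[nH]c2ccccc12 | starting material
2 | 2-(1H-indol-3-yl)-N-methoxy-N-methylacetamide | CON(C)C(=O)Cc1c[nH]c2ccccc12 | intermediate
3 | N-methoxy-N-methyl-2-(1-tosylindol-3-yl)acetamide | CON(C)C(=O)Cc1cn(S(=O)(=O)c2ccc(C)cc2)c2ccccc12 | intermediate
4 | 1-(1-tosylindol-3-yl)butan-2-one | CCC(=O)Cc1cn(S(=O)(=O)c2ccc(C)cc2)c2ccccc12 | intermediate
5 | indole-3-carboxaldehyde | O=Cc1c[nH]c2ccccc12 | starting material
6 | 1-tosylindole-3-carboxaldehyde | O=Cc1cn(S(=O)(=O)c2ccc(C)cc2)c2ccccc12 | intermediate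
7 | (E)-1,2-bis(1-tosylindol-3-yl)pent-1-en-3-one | CCC(=O)/C(c1cn(S(=O)(=O)c2ccc(C)cc2)c2ccccc12)=C/c1cn(S(=O)(=O)c2ccc(C)cc2)c2ccccc12 | intermediate
8 | glycine methyl ester hydrochloride | COC(=O)CN.Cl | starting material
9 | methyl N-[(1E)-1,2-bis(1-tosylindol-3-yl)pent-1-en-3-ylidene]glycinate (C=N geometry open) | CCC(=NCC(=O)OC)/C(c1cn(S(=O)(=O)c2ccc(C)cc2)c2ccccc12)=C/c1cn(S(=O)(=O)c2ccc(C)cc2)c2ccccc12 | intermediate
10 | methyl 5-ethyl-3,4-bis(1-tosylindol-3-yl)-3,4-dihydro-2H-pyrrole-2-carboxylate (racemic; the 2,3-trans-3,4-trans isomer expected after base equilibration is drawn; other diastereomers converge on 11) | CCC1=N[C@H](C(=O)OC)[C@@H](c2cn(S(=O)(=O)c3ccc(C)cc3)c3ccccc23)[C@@H]1c1cn(S(=O)(=O)c2ccc(C)cc2)c2ccccc12 | intermediate (not isolated)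
11 | methyl 5-ethyl-3,4-bis(1-tosylindol-3-yl)-1H-pyrrole-2-carboxylate | CCc1[nH]c(C(=O)OC)c(-c2cn(S(=O)(=O)c3ccc(C)cc3)c3ccccc23)c1-c1cn(S(=O)(=O)c2ccc(C)cc2)c2ccccc12 | intermediate
12 | methyl 5-acetyl-3,4-bis(1-tosylindol-3-yl)-1H-pyrrole-2-carboxylate | CC(=O)c1[nH]c(C(=O)OC)c(-c2cn(S(=O)(=O)c3ccc(C)cc3)c3ccccc23)c1-c1cn(S(=O)(=O)c2ccc(C)cc2)c2ccccc12 | intermediate
13 | 5-acetyl-3,4-di(1H-indol-3-yl)-1H-pyrrole-2-carboxylic acid | CC(=O)c1[nH]c(C(=O)O)c(-c2c[nH]c3ccccc23)c1-c1c[nH]c2ccccc12 | target

**Step count**

Total: 9 steps. Longest linear sequence: 8 steps (steps 1, 2, 3, 5, 6, 7, 8, 9 from indole-3-acetic acid); step 4 is a one-step side branch.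

**Steps most likely to fail**

Step 6. Condensation at the hindered carbonyl may stall, the amine may add in conjugate fashion, or the free glycinate may self-condense before the imine forms. The fallback sets out from 7 and comes back at 9 and replaces amine condensation by a water-free aza-Wittig reaction. Commercial methyl azidoacetate (COC(=O)CN=[N+]=[N-]) is treated with PPh3 in THF (Staudinger reaction) to give methyl N-(triphenylphosphoranylidene)glycinate F1. Heating F1 with 7 in toluene should form the C=N bond irreversibly, with no free amine present, and deliver 9.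

Step 7. The stabilized anion may be slow to close and instead undergo a 1,3-proton shift to the conjugated 2-azadiene or add to a second molecule. The fallback sets out from 7 and comes back at 10; it makes the C2–C3 bond first by a polar addition and closes the ring by C=N formation. Base-mediated Michael addition of commercial N-(diphenylmethylene)glycine methyl ester (COC(=O)CN=C(c1ccccc1)c1ccccc1; DBU, LiBr, THF) to 7 should give methyl 2-[(diphenylmethylidene)amino]-5-oxo-3,4-bis(1-tosylindol-3-yl)heptanoate F2. Hydrolysis of the benzophenone imine with 1 M HCl in THF gives methyl 2-amino-5-oxo-3,4-bis(1-tosylindol-3-yl)heptanoate F3 as its hydrochloride. On neutralization with NaHCO3, F3 should condense intramolecularly (5-exo-trig attack of the amine on the ketone) to pyrroline 10, which is dehydrogenated with DDQ as in the second stage of step 7 to give 11.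

Step 8. The one-electron oxidant may attack the indole rings, over-oxidize, or stop at the carbinol or its nitrate ester. The fallback sets out from 11 and comes back at 12 and uses a two-electron acetoxylation followed by a separate alcohol oxidation. Lead tetraacetate, Pb(OAc)4, in AcOH should acetoxylate the α-carbon of the ethyl group to give methyl 5-(1-acetoxyethyl)-3,4-bis(1-tosylindol-3-yl)-1H-pyrrole-2-carboxylate F4. Solvolysis in aqueous acetone with NaHCO3 gives methyl 5-(1-hydroxyethyl)-3,4-bis(1-tosylindol-3-yl)-1H-pyrrole-2-carboxylate F5. Manganese dioxide, MnO2, in CH2Cl2 then oxidizes this pyrrolic carbinol to 12.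

**Further compounds**

F1 | step 6 | methyl N-(triphenylphosphoranylidene)glycinate | COC(=O)CN=P(c1ccccc1)(c1ccccc1)c1ccccc1
F2 | step 7 | methyl 2-[(diphenylmethylidene)amino]-5-oxo-3,4-bis(1-tosylindol-3-yl)heptanoate (mixture of racemic diastereomers) | CCC(=O)C(c1cn(S(=O)(=O)c2ccc(C)cc2)c2ccccc12)C(c1cn(S(=O)(=O)c2ccc(C)cc2)c2ccccc12)C(N=C(c1ccccc1)c1ccccc1)C(=O)OC
F3 | step 7 | methyl 2-amino-5-oxo-3,4-bis(1-tosylindol-3-yl)heptanoate (mixture of racemic diastereomers, handled as hydrochloride) | CCC(=O)C(c1cn(S(=O)(=O)c2ccc(C)cc2)c2ccccc12)C(c1cn(S(=O)(=O)c2ccc(C)cc2)c2ccccc12)C(N)C(=O)OC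
F4 | step 8 | methyl 5-(1-acetoxyethyl)-3,4-bis(1-tosylindol-3-yl)-1H-pyrrole-2-carboxylate (racemic) | CC(OC(C)=O)c1[nH]c(C(=O)OC)c(-c2cn(S(=O)(=O)c3ccc(C)cc3)c3ccccc23)c1-c1cn(S(=O)(=O)c2ccc(C)cc2)c2ccccc12
F5 | step 8 | methyl 5-(1-hydroxyethyl)-3,4-bis(1-tosylindol-3-yl)-1H-pyrrole-2-carboxylate (racemic) | CC(O)c1[nH]c(C(=O)OC)c(-c2cn(S(=O)(=O)c3ccc(C)cc3)c3ccccc23)c1-c1cn(S(=O)(=O)c2ccc(C)cc2)c2ccccc12
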